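In a closed flask D, G (with X counted in it), E and Q, one Q counting as two, add up to the charge. So after 10.0 min the north-east run had sent 8.60% of its charge past G and the north run 8.00%, while the fraction still in G read 7.9% against 0.8%. I had to choose the charge of D for the next run, low or high, to get the most free G at the end.

| flask | D | J | remark | time | volume of the second phase over the first |
|---|---|---|---|---|---|
| north-east | 0.037 M | 0.055 M | run made earlier |  |  |
| north | 0.15 M | 0.055 M | run made earlier |  |  |
| west | 0.35 M | 0.055 M | run made earlier |  |  |
| epsilon | 0.050 M | 0.0550 M |  | 10 min | 1.0 |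
| delta | 0.10 M | 0.0550 M |  | 10 min | 1.0 |
| beta | 0.20 M | 0.0550 M |  | 10 min | 1.0 |
| theta | 0.40 M | 0.0550 M |  | 10 min | 1.0 |

| run | time / min | G / % | D / % |
|---|---|---|---|
| north-east | 2.00 | 0.8 | 98.7 |
| north-east | 4.00 | 3.1 | 96.5 |
| north-east | 6.00 | 5.0 | 91.8 |
| north-east | 8.00 | 7.2 | 87.5 |
| north-east | 10.0 | 7.9 | 83.5 |
| north | 0.833 | 0.1 | 99.4 |
| north | 1.50 | 0.3 | 99.6 |
| north | 3.00 | 1.0 | 99.1 |
| north | 5.00 | 0.7 | 96.4 |
| north | 10.0 | 0.8 | 91.2 |
| west | 2.00 | 0 | 98.8 |
| west | 4.00 | 0.2 | 98.0 |
| west | 6.00 | 0 | 98.3 |
| west | 8.00 | 0 | 96.9 |
| west | 10.0 | 0.1 | 94.9 |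

(each reading ± 0.5 percentage points)

- a species is counted by the D in it: one Q counts as two
- amounts and yields of G count X too
- in the second phase: J; everything else is in the first
- charges count per volume of the first phase; a concentration in a rate is the amount of a species over the volume of its own phase; every rate counts per litre of the first phase
- the analysis behind the earlier runs scatters by 0.5 percentage points, standard deviation
- on the list of suspects stand: Z + G <-> X; Z <-> J; D + G -> Q; D + Z -> G; G <-> E
- the earlier runs hold the two phases in the same ratio of volumes as the flask asked about
- the concentration of G that is asked is that of its free form alone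
- "hardly changes" means that all values lie within two and a half points (for a concentration: within two and a half percent of the largest)

- [G] (only what is free in solution, in the first phase) at the end for epsilon, delta, beta, theta, in this order
- how the row runs (hardly changes / falls, then rises / falls all the way / rises, then falls / rises all the way)

The choice hung on how steeply the end fraction of G drops as the charge rises. Read from those two ends, the slope came to 1.64, and I call it the fall exponent, the percent by which the end fraction of G drops per percent more D charged, an apparent order. A concentration is the charge times its fraction, so on such a line, at the same time and the same charge of J, an exponent above one means that more D leaves less G, X counted. The north reading of 0.8% carries a scatter of 0.5 percentage points, but with it taken one standard deviation higher the exponent is still 1.29. Carried on to the west run, the line gives 0.200%, and that run read 0.1% with a scatter of 0.5 points. So I would charge the epsilon flask, and for the four flasks, X counted with G, I committed to 0.00241 M, 0.00155 M, 9.99 × 10⁻⁴ M and 6.43 × 10⁻⁴ M.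

The forecast for free G, lower than my row at both ends, gave 0.0018 M, 0.0012 M, 7.000 × 10⁻⁴ M and 3.000 × 10⁻⁴ M, a row that falls all the way, saying of the level of G that “it drops strongly as D rises”.

The flasks gave, as free G, 0.00265 M, 0.00215 M, 0.00128 M and 6.65 × 10⁻⁴ M: the row falls all the way.

    Z + G ⇌ X, settled at all times (K = 20.0 M⁻¹)
    Z ⇌ J, rate k2*([Z] - [J]/K2) per volume of the first phase (partition coefficient = 5.60, kL = 0.00170 s⁻¹)
    D + G → Q (k = 0.0520 M⁻¹ s⁻¹)
    D + Z → G (k = 0.130 M⁻¹ s⁻¹)
    G ⇌ E (K = 1.20, k = 0.00120 s⁻¹)

With the exponent 1.64, the line had given the epsilon flask 4.83% of its charge as G, against 5.51% found, and the theta flask 0.161%, against 0.167% found. In the epsilon flask D was used by D + Z into G 3.1 times as fast as by D + G into Q at 4.55 min, and at 10.0 min that ratio stood at 1.8.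

The data are calculated with made-up constants; noise was put on by code.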